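Everything rests on cutting the oxane at O–C15 and the oxolane at O8–C11, with the chain divided at C9–C10. The key step exploits the placement of two carbons around spiro C11. Oxane carbon C15, which bears the ring oxygen, is δ to C11, and oxolane carbinol C8 is γ. An open-chain C11 ketone with free C8–OH and a 15S chloride therefore closes the oxolane as a hemiketal. Its hydroxyl then displaces chloride with inversion, closing the oxane and fixing C11 and C15 in one operation. The precursor, silylated at O6, O16 and O21, derives from the anti-chlorohydrin of (R)-citronellal and an epoxide from ethyl (R)-4-chloro-3-hydroxybutanoate, joined by acetylide–epoxide opening and gold-catalysed hydration.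

Key step: step 16

Numbering: C1 = vinyl CH2, C11 = spiro carbon, C21 = CH2OH. TBS = tert-butyldimethylsilyl.

Assumption: (2R,5R)-2,5-diphenylpyrrolidine is taken to deliver chlorine to the Si face of C2 of the E-enamine (2S product). The sense is checked on compound 5, and the (2S,5S) catalyst is used if it proves opposite.

Remark: the C8 descriptor changes from R (15–23) to S (25–30) only because C9 loses its CIP rank when chlorine or epoxide oxygen is replaced by carbon. No bond to C8 is ever broken.

Step 1
Reactants: 1 (R)-citronellal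
Product: 2 (2S,3R)-2-chloro-3,7-dimethyloct-6-enal
Conditions: NCS (1.2 equiv), (2R,5R)-2,5-diphenylpyrrolidine (10 mol %), CH2Cl2, 0 °C → rt; pentane, filtration, cold concentration; used at once
Reagents that add atoms: N-chlorosuccinimide, O=C1CCC(=O)N1Cl
Why: Enamine-catalysed electrophilic α-chlorination, a reaction type already applied to citronellal, in which the phenyl group flanking the enamine carbon blocks one face so that chlorine should arrive on the Si face under catalyst control and set the 2S centre (C15) regardless of the C14 methyl.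

Step 2
Reactants: 2 (2S,3R)-2-chloro-3,7-dimethyloct-6-enal; 3 propargyl bromide
Product: 5 anti-chlorohydrin (4R,5S,6R)-5-chloro-6,10-dimethylundec-9-en-1-yn-4-ol (14R,15S,16R), via allenylmagnesium bromide 4 (not isolated)
Conditions: 3, Mg, ZnBr2 (2 mol %), Et2O, 0 °C; then crude 2, Et2O, −78 °C; sat. aq NH4Cl at −78 °C; chromatographic removal of minor diastereomers
Reagents that add atoms: none
Why: SE2′ addition of the allenyl Grignard reagent gives the homopropargylic alcohol, the Cornforth (polar Felkin–Anh) arrangement of the α-chloroaldehyde should steer attack to the face that sets 16R (1,2-anti to chlorine), and the cold quench keeps the magnesium alkoxide from closing to an epoxide.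

Step 3
Reactants: 5 anti-chlorohydrin
Product: 6 C16 TBS ether of 5
Conditions: TBSOTf (1.3 equiv), 2,6-lutidine (2 equiv), CH2Cl2, −78 → 0 °C
Reagents that add atoms: tert-butyldimethylsilyl triflate, CC(C)(C)[Si](C)(C)OS(=O)(=O)C(F)(F)F
Why: Silyl triflate silylation under a hindered, weakly basic pyridine never produces a free alkoxide, so the C16 hydroxyl should be capped without epoxide closure, which also makes the later organolithium steps possible.

Step 4
Reactants: 6 C16 TBS ether; 7 ethylene oxide
Product: 9 (6R,7S,8R)-7-chloro-6-(TBSO)-8,12-dimethyltridec-11-en-3-yn-1-ol, via lithium acetylide 8 (not isolated)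
Conditions: n-BuLi (1.05 equiv), THF, −78 °C; BF3·OEt2 (1.2 equiv); 7 (THF solution, 3 equiv), −78 °C
Reagents that add atoms: none
Why: Yamaguchi–Hirao alkynylation, in which deprotonation of the terminal alkyne at −78 °C is far faster than any attack of n-BuLi on the secondary chloride and the acetylide opens the BF3-activated epoxide to add C20–C21 as a primary alcohol.

Step 5
Reactants: 9 primary alcohol
Product: 10 C16,C21 bis-TBS ether of 9
Conditions: TBSCl (1.2 equiv), imidazole (2 equiv), CH2Cl2, rt
Reagents that add atoms: tert-butyldimethylsilyl chloride, CC(C)(C)[Si](C)(C)Cl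
Why: Imidazole-promoted silylation of an unhindered primary alcohol, which removes the last acidic proton before the second acetylide step.

Step 6
Reactants: 10 bis-TBS enyne
Product: 12 (4R,5S,6R)-5-chloro-4-methyl-6,11-bis(TBSO)undec-8-ynal (C11 aldehyde), via secondary ozonide 11 (not isolated)
Conditions: O3/O2, CH2Cl2, −78 °C, Sudan Red 7B end point; PPh3, −78 °C → rt; chromatography
Reagents that add atoms: ozone, [O-][O+]=O
Why: Chemoselective ozonolysis, since the electron-rich trisubstituted alkene consumes ozone far faster than an internal alkyne, so titration to the dye end point and phosphine reduction should give the aldehyde with C18≡C19 intact, which is why cleavage precedes semihydrogenation.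

Step 7
Reactants: 12 ynal
Product: 13 (4R,5S,6R,8Z)-5-chloro-4-methyl-6,11-bis(TBSO)undec-8-enal
Conditions: H2 (1 atm), Lindlar catalyst, quinoline, EtOAc–hexane, rt, stopped at one equivalent of H2
Reagents that add atoms: none
Why: Lindlar semihydrogenation, with syn delivery of hydrogen to the only alkyne present setting the 18Z alkene, placed here because the other alkene is already cleaved and the terminal alkyne is not yet installed, while aldehyde, chloride and silyl ethers are inert.

Step 8
Reactants: 13 Z-enal
Product: 14 (5R,6S,7R,9Z)-6-chloro-5-methyl-7,12-bis(TBSO)dodec-9-en-1-yne (C10–C21 fragment)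
Conditions: dimethyl (1-diazo-2-oxopropyl)phosphonate (1.3 equiv), K2CO3 (2 equiv), MeOH, 0 °C → rt
Reagents that add atoms: Ohira–Bestmann reagent, CC(=O)C(=[N+]=[N-])P(=O)(OC)OC
Why: Ohira–Bestmann (Seyferth–Gilbert) homologation adds C10 to an aldehyde whose α-carbon is a plain CH2, and carbonate in methanol cannot harm the chloride because its neighbouring oxygen is silylated.

Step 9
Reactants: 15 ethyl (3R)-4-chloro-3-hydroxybutanoate
Product: 16 (3R)-4-chloro-3-hydroxy-N-methoxy-N-methylbutanamide
Conditions: MeNH(OMe)·HCl (3 equiv), AlMe3 (3 equiv), CH2Cl2, 0 °C → rt; Rochelle salt work-up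
Reagents that add atoms: N,O-dimethylhydroxylamine hydrochloride, CNOC.Cl
Why: Aluminium-amide aminolysis of an ester (Weinreb amide synthesis), a non-basic method that tolerates the free hydroxyl and the primary chloride and leaves C8 untouched.

Step 10
Reactants: 16 Weinreb amide; 17 5-bromopent-1-ene
Product: 19 (2R)-1-chloro-2-hydroxynon-8-en-4-one, via pent-4-enylmagnesium bromide 18 (not isolated)
Conditions: 17, Mg, THF; then 16 (18 in 2.5 equiv), THF, −20 → 0 °C; aq NH4Cl
Reagents that add atoms: none
Why: Weinreb ketone synthesis, in which the first equivalent of Grignard reagent deprotonates the hydroxyl and the second forms the stable magnesium chelate that collapses only on work-up, so over-addition is excluded and at or below 0 °C the chlorohydrin alkoxide should not close.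

Step 11
Reactants: 19 β-hydroxy ketone
Product: 20 (2R,4S)-1-chloro-4-hydroxynon-8-en-2-yl benzoate (O8 benzoate, free 6S hydroxyl)
Conditions: PhCHO (5 equiv), SmI2 (0.3 equiv, premixed with the aldehyde), THF, −10 °C
Reagents that add atoms: benzaldehyde, O=Cc1ccccc1
Why: Evans–Tishchenko reduction, in which the C8 hydroxyl forms a samarium-bound hemiacetal with benzaldehyde and passes its hydride to C6 through a chair-like bicyclic transition state, setting 6S (1,3-anti to C8) and differentiating the two oxygens at the same time.

Step 12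
Reactants: 20 hydroxy benzoate
Product: 21 (2R,4S)-4-(TBSO)-1-chloronon-8-en-2-yl benzoate
Conditions: TBSOTf (1.2 equiv), 2,6-lutidine (2 equiv), CH2Cl2, −78 → 0 °C
Reagents that add atoms: tert-butyldimethylsilyl triflate, CC(C)(C)[Si](C)(C)OS(=O)(=O)C(F)(F)F
Why: Fast low-temperature triflate silylation should cap O6 before the benzoate can migrate from O8, which locks the differentiation gained in step 11.

Step 13
Reactants: 21 silyloxy benzoate
Product: 23 (2R)-2-[(2S)-2-(TBSO)hept-6-enyl]oxirane (C1–C9 fragment), via C8 chlorohydrin 22 (not isolated)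
Conditions: K2CO3 (2 equiv), MeOH, 0 °C → rt
Reagents that add atoms: none
Why: Base-catalysed transesterification frees O8, whose alkoxide displaces the adjacent primary chloride (intramolecular Williamson closure, 3-exo-tet), and since only the C9–Cl bond breaks C8 keeps its configuration.

Step 14
Reactants: 14 terminal alkyne; 23 epoxide
Product: 25 (6S,8S,14R,15S,16R,18Z)-15-chloro-14-methyl-6,16,21-tris(TBSO)henicosa-1,18-dien-10-yn-8-ol, via lithium acetylide 24 (not isolated)
Conditions: 14 (1.3 equiv), n-BuLi (1.25 equiv), THF, −78 °C; BF3·OEt2 (1.3 equiv); 23 (1.0 equiv), −78 °C; excess 14 recovered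
Reagents that add atoms: none
Why: Yamaguchi–Hirao alkynylation of the BF3-activated terminal epoxide at unhindered C9 forms C9–C10 and releases O8 as the only free hydroxyl, while the doubly flanked secondary chloride and the silyl ethers are inert at −78 °C.

Step 15
Reactants: 25 homopropargylic alcohol
Product: 27 (6S,8S,14R,15S,16R,18Z)-15-chloro-8-hydroxy-14-methyl-6,16,21-tris(TBSO)henicosa-1,18-dien-11-one, via 2,3-dihydrofuran 26 (not isolated)
Conditions: Ph3PAuNTf2 (5 mol %), THF–H2O 20:1, rt; PPTS (10 mol %) to finish hydration
Reagents that add atoms: water, O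
Why: Gold(I)-catalysed 5-endo-dig hydroalkoxylation of a homopropargylic alcohol followed by hydration of the cyclic enol ether, in which O8 can reach only C11 (attack at C10 would need a four-membered ring), so the carbonyl should appear at C11 alone and no stereocentre is touched.

Step 16
Reactants: 27 C11 ketone with free C8–OH and 15S chloride
Product: 29 6,16,21-tris-O-TBS attenol A (6S,8S,11S,14R,15R,16R,18Z), via oxolane hemiketal 28 (not isolated)
Conditions: AgOTf (3 equiv), Ag2O (3 equiv), THF, dark, rt → 50 °C; Celite filtration, aq NaCl wash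
Reagents that add atoms: none
Why: Proposed new method: the γ-hydroxy ketone 27 equilibrates with its 2-hydroxyoxolane 28 (5-exo-trig addition of O8 to C11), and the hemiketal hydroxyl then attacks C15 opposite the silver-activated C–Cl bond in a 6-exo-tet SN2 displacement that closes the oxane and makes C11 the spiro centre, while direct participation of the ketone oxygen followed by capture by O8 would converge on the same product. The closest known reaction type is the stereospecific silver(I)- or heat-promoted cycloetherification of chlorohydrins and chloropolyols with inversion, including ketalisation–chloride displacement cascades to spiroketals, all of which close five-membered rings, so the six-membered closure at a chloride branched on both flanks is the untested extension. C15 is controlled by inversion (15S chloride to 15R ether), because the electron-withdrawing C16 oxygen disfavours a free cation and should keep the substitution concerted. C11 is controlled by a chair transition state with the C14 methyl and the C16 chain equatorial and the oxolane oxygen axial (anomeric effect), and since this is also the thermodynamic isomer any epimer can be equilibrated with catalytic PPTS in CH2Cl2 at this fully protected stage. The step needs the C11 oxygen alone to reach C15 and no further oxygen to reach C11, which the substrate secures because O8 is the only free hydroxyl, the C16 silyl ether shuts off epoxide closure (net retention) and the 1,2-hydride shift of a free chlorohydrin, and the C6 silyl ether prevents an O6/O8 2,8-dioxabicyclo[3.2.1]octane ketal. Ag2O consumes triflic acid as it forms, so the silyl ethers and the new ketal never meet acid.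

Step 17
Reactants: 29 tris-TBS attenol A
Product: 30 attenol A
Conditions: TBAF (6 equiv), THF, rt → 40 °C; aqueous work-up
Reagents that add atoms: none
Why: Fluoride-induced desilylation, chosen over acid because no chlorohydrin or other base-sensitive group remains whereas acid could let the freed O16 or O6 re-open the spiroketal to bicyclic ketals, so all six stereocentres and the Z alkene should be retained.

Compound list
1 | (R)-citronellal | CC(C)=CCC[C@@H](C)CC=O | starting material
2 | (2S,3R)-2-chloro-3,7-dimethyloct-6-enal | CC(C)=CCC[C@@H](C)[C@@H](C=O)Cl | intermediate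
3 | propargyl bromide | C#CCBr | starting material
4 | allenylmagnesium bromide | C=C=C[Mg]Br | intermediate
5 | (4R,5S,6R)-5-chloro-6,10-dimethylundec-9-en-1-yn-4-ol | CC(C)=CCC[C@@H](C)[C@@H]([C@H](O)CC#C)Cl | intermediate
6 | C16 TBS ether of 5 | CC(C)=CCC[C@@H](C)[C@@H]([C@H](O[Si](C)(C)C(C)(C)C)CC#C)Cl | intermediate
7 | ethylene oxide | C1CO1 | starting material
8 | lithium acetylide of 6 | CC(C)=CCC[C@@H](C)[C@@H]([C@H](O[Si](C)(C)C(C)(C)C)CC#C[Li])Cl | intermediate
9 | (6R,7S,8R)-7-chloro-6-(TBSO)-8,12-dimethyltridec-11-en-3-yn-1-ol | CC(C)=CCC[C@@H](C)[C@@H]([C@H](O[Si](C)(C)C(C)(C)C)CC#CCCO)Cl | intermediate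
10 | C16,C21 bis-TBS ether of 9 | CC(C)=CCC[C@@H](C)[C@@H]([C@H](O[Si](C)(C)C(C)(C)C)CC#CCCO[Si](C)(C)C(C)(C)C)Cl | intermediate
11 | secondary ozonide (3,3-dimethyl-1,2,4-trioxolane) of 10 | CC1(C)OOC(CC[C@@H](C)[C@@H]([C@H](O[Si](C)(C)C(C)(C)C)CC#CCCO[Si](C)(C)C(C)(C)C)Cl)O1 | intermediate
12 | (4R,5S,6R)-5-chloro-4-methyl-6,11-bis(TBSO)undec-8-ynal | O=CCC[C@@H](C)[C@@H]([C@H](O[Si](C)(C)C(C)(C)C)CC#CCCO[Si](C)(C)C(C)(C)C)Cl | intermediate
13 | (4R,5S,6R,8Z)-5-chloro-4-methyl-6,11-bis(TBSO)undec-8-enal | O=CCC[C@@H](C)[C@@H]([C@H](O[Si](C)(C)C(C)(C)C)C/C=C\CCO[Si](C)(C)C(C)(C)C)Cl | intermediate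
14 | (5R,6S,7R,9Z)-6-chloro-5-methyl-7,12-bis(TBSO)dodec-9-en-1-yne | C#CCC[C@@H](C)[C@@H]([C@H](O[Si](C)(C)C(C)(C)C)C/C=C\CCO[Si](C)(C)C(C)(C)C)Cl | intermediate
15 | ethyl (3R)-4-chloro-3-hydroxybutanoate | CCOC(=O)C[C@@H](O)CCl | starting material
16 | (3R)-4-chloro-3-hydroxy-N-methoxy-N-methylbutanamide | CON(C)C(=O)C[C@@H](O)CCl | intermediate
17 | 5-bromopent-1-ene | C=CCCCBr | starting material
18 | pent-4-enylmagnesium bromide | C=CCCC[Mg]Br | intermediate
19 | (2R)-1-chloro-2-hydroxynon-8-en-4-one | C=CCCCC(=O)C[C@@H](O)CCl | intermediate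
20 | (2R,4S)-1-chloro-4-hydroxynon-8-en-2-yl benzoate | C=CCCC[C@H](O)C[C@@H](OC(=O)c1ccccc1)CCl | intermediate
21 | (2R,4S)-4-(TBSO)-1-chloronon-8-en-2-yl benzoate | C=CCCC[C@H](O[Si](C)(C)C(C)(C)C)C[C@@H](OC(=O)c1ccccc1)CCl | intermediate
22 | (2R,4S)-4-(TBSO)-1-chloronon-8-en-2-ol | C=CCCC[C@H](O[Si](C)(C)C(C)(C)C)C[C@@H](O)CCl | intermediate
23 | (2R)-2-[(2S)-2-(TBSO)hept-6-enyl]oxirane | C=CCCC[C@H](O[Si](C)(C)C(C)(C)C)C[C@@H]1CO1 | intermediate
24 | lithium acetylide of 14 | [Li]C#CCC[C@@H](C)[C@@H]([C@H](O[Si](C)(C)C(C)(C)C)C/C=C\CCO[Si](C)(C)C(C)(C)C)Cl | intermediate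
25 | coupled C1–C21 alkynol (6S,8S,14R,15S,16R,18Z) | C=CCCC[C@H](O[Si](C)(C)C(C)(C)C)C[C@@H](O)CC#CCC[C@@H](C)[C@@H]([C@H](O[Si](C)(C)C(C)(C)C)C/C=C\CCO[Si](C)(C)C(C)(C)C)Cl | intermediate
26 | 2,3-dihydrofuran (O8–C11 enol ether, C10=C11) | C=CCCC[C@H](O[Si](C)(C)C(C)(C)C)C[C@@H]1CC=C(CC[C@@H](C)[C@@H]([C@H](O[Si](C)(C)C(C)(C)C)C/C=C\CCO[Si](C)(C)C(C)(C)C)Cl)O1 | intermediate
27 | C11 ketone, free C8–OH, 15S chloride, O6/O16/O21 TBS | C=CCCC[C@H](O[Si](C)(C)C(C)(C)C)C[C@@H](O)CCC(=O)CC[C@@H](C)[C@@H]([C@H](O[Si](C)(C)C(C)(C)C)C/C=C\CCO[Si](C)(C)C(C)(C)C)Cl | intermediate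
28 | oxolane hemiketal of 27 (reacting 11R epimer; epimers interconvert through 27) | C=CCCC[C@H](O[Si](C)(C)C(C)(C)C)C[C@@H]1CC[C@@](O)(CC[C@@H](C)[C@@H]([C@H](O[Si](C)(C)C(C)(C)C)C/C=C\CCO[Si](C)(C)C(C)(C)C)Cl)O1 | intermediate
29 | 6,16,21-tris-O-TBS attenol A | C=CCCC[C@H](O[Si](C)(C)C(C)(C)C)C[C@@H]1CC[C@@]2(CC[C@@H](C)[C@H]([C@H](O[Si](C)(C)C(C)(C)C)C/C=C\CCO[Si](C)(C)C(C)(C)C)O2)O1 | intermediate
30 | attenol A | C=CCCC[C@H](O)C[C@@H]1CC[C@@]2(CC[C@@H](C)[C@H]([C@H](O)C/C=C\CCO)O2)O1 | target

Total step count: 17. Longest linear sequence: 12 steps (steps 1–8 and 14–17, from (R)-citronellal).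

Steps most likely to fail

Step 16 (new method). The six-membered closure at a chloride branched on both flanks may be slower than silver-induced loss of HCl towards C14, or may not start at all. The fallback sets out from 27 and rejoins the route at 30, using known chemistry only.
- Aqueous HF in MeCN removes the three silyl groups to give the keto tetraol chloride F1.
- Ac2O, pyridine and DMAP convert it into the tetraacetate F2.
- AgOTf with 2,6-di-tert-butylpyridine in wet dioxane at 60 °C lets the C16 acetate displace the C15 chloride from the rear. This is five-membered neighbouring-group participation, the wet Woodward–Prévost manifold.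
- Hydrolysis at the former acetyl carbon leaves the 15R-hydroxy tetraacetate F3. Any O15/O16 acyl-shifted material converges in the next operation.
- K2CO3 in MeOH gives the keto pentaol F4.
- PPTS in CH2Cl2–MeOH closes it by classical thermodynamic spiroketalisation to 30.
- Partial diversion into the bicyclic ketal through O15 and O16 then has to be corrected by chromatography and re-equilibration.

Step 2. Facial selectivity may be poor in the very fast, closed-transition-state Grignard addition, and the basic reagent may epimerise C15 before it adds. The fallback sets out from 4 and 2 and rejoins at 5.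
- Reagent 4 is quenched with Bu3SnCl and distilled to give allenyltributylstannane F5.
- F5 is added to 2 with BF3·OEt2 in CH2Cl2 at −78 °C, followed by a KF work-up.
- This non-basic Lewis-acid SE2′ addition runs through an open antiperiplanar transition state. There the polar Felkin–Anh/Cornforth bias of the α-chloroaldehyde should be expressed more fully.

Step 1. The C15 configuration may erode by enolisation during chlorination and work-up, and catalyst control may be incomplete if the C14 methyl is mismatched. The fallback sets out from 1 and rejoins at 2.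
- The chlorination mixture is reduced in the same flask with NaBH4 in MeOH at 0 °C to (2S,3R)-2-chloro-3,7-dimethyloct-6-en-1-ol F6.
- F6 is configurationally stable and can be freed from its 2R epimer by chromatography.
- It is oxidised with Dess–Martin periodinane and NaHCO3 in CH2Cl2 immediately before step 2.

Further compounds
F1 | step 16 | (6S,8S,14R,15S,16R,18Z)-15-chloro-6,8,16,21-tetrahydroxy-14-methylhenicosa-1,18-dien-11-one | C=CCCC[C@H](O)C[C@@H](O)CCC(=O)CC[C@@H](C)[C@@H]([C@H](O)C/C=C\CCO)Cl
F2 | step 16 | 6,8,16,21-tetraacetate of F1 | C=CCCC[C@H](OC(C)=O)C[C@@H](OC(C)=O)CCC(=O)CC[C@@H](C)[C@@H]([C@H](OC(C)=O)C/C=C\CCOC(C)=O)Cl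
F3 | step 16 | (15R)-15-hydroxy 6,8,16,21-tetraacetate of the C11 ketone | C=CCCC[C@H](OC(C)=O)C[C@@H](OC(C)=O)CCC(=O)CC[C@@H](C)[C@H]([C@H](OC(C)=O)C/C=C\CCOC(C)=O)O
F4 | step 16 | (6S,8S,14R,15R,16R,18Z)-6,8,15,16,21-pentahydroxy-14-methylhenicosa-1,18-dien-11-one | C=CCCC[C@H](O)C[C@@H](O)CCC(=O)CC[C@@H](C)[C@H]([C@H](O)C/C=C\CCO)O
F5 | step 2 | allenyltributylstannane | C=C=C[Sn](CCCC)(CCCC)CCCC
F6 | step 1 | (2S,3R)-2-chloro-3,7-dimethyloct-6-en-1-ol | CC(C)=CCC[C@@H](C)[C@@H](CO)Cl
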